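## Analysis of the target

The target is a single oxolane (tetrahydrofuran) ring, O1–C2–C3–C4–C5, substituted at every carbon: C2 and C5 carry 4-hydroxy-3,5-dimethoxyphenyl (syringyl) groups, and C3 and C4 carry hydroxymethyl groups. The four contiguous stereocentres are (2R,3S,4R,5S), and a mirror plane through O1 and the midpoint of C3–C4 exchanges the two halves, so the compound is meso and no absolute stereocontrol is needed. The relative configuration is 2,3-trans, 3,4-cis, 4,5-trans: both aryl groups lie on one face of the ring and both hydroxymethyl groups on the other. The sensitive features are the two electron-rich free phenols (oxidation) and the two ring C–O bonds, each secondary and benzylic, which can ionise under acid or Lewis acid and can be hydrogenolysed. The difficulty is the cis pair of hydroxymethyl groups that is at the same time anti to both aryl groups; hydrogenation of a ring alkene that already carries the C3/C4 carbons would place them on the wrong face. The strategy rests on this face relationship: C3 and C4 look as if a two-carbon unit had added suprafacially to the C3=C4 double bond of a cis-2,5-diaryl-2,5-dihydrofuran, from the face that carries only H2 and H5. Because that dihydrofuran keeps the mirror plane, the orientation of an unsymmetrical two-carbon unit does not matter.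

## Retrosynthetic reasoning

19 ⇒ 18. The two aryl O–CH2Ph bonds are cut. The phenols travel as benzyl ethers because these survive carbanion addition, reductive dechlorination, enolisation, peroxide oxidation, glycol-type cleavage and hydride reduction, and come off last under neutral conditions. The forward step must cleave the aryl benzyl ethers without hydrogenolysing the ring C–O bonds.

18 ⇒ 17. No skeletal bond is cut. The two hydroxymethyl carbons are raised to a formyl and a carboxyl carbon, held together as the cis-fused hydroxylactone 17 (ring tautomer of aldehyde acid 16). This makes them the two ends of a cleaved C–C bond, and the cis-fused bicycle guards the C3/C4 configuration. The forward step is an exhaustive hydride reduction.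

17 ⇒ 15 ⇒ 13 ⇒ 12. Reconnecting the formyl and carboxyl carbons gives cyclobutanone 12, so the bond cleaved in the forward direction is C6–C7 (carbonyl carbon to methylene). Cleavage on the other side of the carbonyl, as in a Baeyer–Villiger insertion, would move the ring-fusion carbon onto oxygen and destroy one of the two C–C bonds the target needs. The forward sequence oxygenates C7 selectively, through silyl enol ether 13, silyloxy epoxide 14 and hydroxy ketone 15, and then cleaves the ketol. Regiochemistry is secure because enolisation toward C5 would put a double bond at the fusion of the four- and five-membered rings.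

12 ⇒ 11. Two chlorine atoms are put back on C7. They serve only as the activating substituents that make 10 electrophilic enough to add to an unactivated alkene, and they leave by reductive dechlorination.

11 ⇒ 8 + 10. This is the key disconnection: C1–C7 and C5–C6 of the bicycle, which are the two exocyclic C–C bonds at C3 and C4 of the oxolane, are cut together in a retro-[2+2]. Cutting here creates both stereocentres in one suprafacial event and lets the C2/C5 aryl groups choose the face; cutting one bond at a time would need two separate face selections. It also leads back to 8, which is meso and whose only stereochemical feature is the cis relation of C2 and C5. The forward reaction has to be face-selective (anti to the aryl groups) and has to spare the ring ether, whose two C–O bonds are each benzylic and allylic. 10 is made in the flask from 9.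

8 ⇒ 7. One ring C–O bond is cut. The forward cyclodehydration inverts exactly one carbinol centre, so cis-8 requires the like (C2-symmetric) diol 7. Cutting C–O and not a ring C–C bond keeps the symmetric 1,4-diaryl C4 chain intact.

7 ⇒ 6. The Z-alkene is traced back to an alkyne, to be reduced by syn semihydrogenation. The chain becomes linear and can be assembled around a two-carbon unit.

6 ⇒ 3 + 4. Both aryl-carbinol C–C bonds are cut, giving two molecules of aldehyde 3 and 4 as a two-carbon dianion equivalent (5). This double disconnection uses the symmetry of the target. The forward addition is not diastereoselective, so only the like racemate 6 is carried on after separation.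

3 ⇒ 1 + 2. The phenol O–benzyl bond is cut; the forward step is an O-benzylation.

## Alternatives that were turned down

Alternative 1: Disconnection of both C2–aryl and C5–aryl bonds. The oxolane core with its two acetoxymethyl groups would be carried as the meso diacid A2. A2 would be made in a few operations (anhydride reduction, acetylation, oxidative alkene cleavage) from the exo oxanorbornene anhydride A4. The key step would be a twofold decarboxylative cross-coupling of A2 with aryl bromide A3 under nickel/photoredox dual catalysis, giving A1, the bis(benzyl ether) diacetate of the target.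
- For: A4 is among the cheapest stereodefined building blocks, and its exo geometry already places the C3/C4 carbons trans to the C2/C5 substituents. The aryl groups arrive last, so analogues would be easy, and the step count would be lower than in the chosen route.
- Against: the coupling erases and re-creates C2 and C5 through α-oxy radicals, so the 2,3-trans and 4,5-trans relations depend on two separate radical captures at nickel. Both must succeed on one molecule, with protodecarboxylation and mono-arylation as obvious leaks. A3 is an electron-rich, hindered partner for oxidative addition.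
- Comparison: on step count and modularity this alternative is stronger. The chosen strategy offers two classical C–C bond formations whose stereochemical course is fixed by a concerted mechanism and simple steric approach control.

Alternative 2: Disconnection of C3–C4 and O1–C5 in a formal [3+2] sense. β-Keto ester A6 would be oxidised by manganese triacetate A8 to an electrophilic α-radical. This radical adds to the alkene carbon of O-benzyl sinapyl acetate A7 that carries the acetoxymethyl group. Oxidation of the benzylic radical to the cation and capture by the enol oxygen would close the 4,5-dihydrofuran A5 with the 4,5-trans relation.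
- For: the ring, two bonds and two stereocentres come from two short fragments in one operation, and the regiochemistry is dictated by benzylic radical stability.
- Against: A5 still holds a tetrasubstituted C2=C3 enol ether that must be reduced. Syn hydrogenation puts the C2 aryl and the C3 ester on the same face (2,3-cis). The face itself is poorly differentiated because the C4 and C5 substituents lie on opposite sides. Epimerisation at C3 has no driving force, since the ester is cis to one neighbour in either configuration.
- Comparison: up to the ring this route is more convergent, and on that point it is stronger. The chosen strategy never has to set the C2/C3 or C3/C4 relation by delivering hydrogen, because C3 and C4 receive their carbon substituents together on the open face.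

Alternative 3: Disconnection of the C4–CH2 and C2–C3 bonds (lactone numbering), a three-component union on a butenolide. CuBr·SMe2-catalysed conjugate addition of the silylmethyl Grignard reagent A11 to the 5-aryl butenolide A10 would form the C4–CH2 bond anti to the aryl group. Trapping the enolate with aldehyde 3 would give the trans,trans lactone A9. Tamao oxidation, lactone reduction and cyclodehydration between the two benzylic carbinols would follow.
- For: conjugate addition–aldol sequences on butenolides are the best-precedented entry to trans,trans-disubstituted butyrolactone lignans, and three contiguous stereocentres come from one. The trans,trans lactone does map onto the 3,4-cis/4,5-trans pattern of the target once the lactone carbonyl is seen as one of the hydroxymethyl carbons.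
- Against: the carbinol centre forms as epimers, and a stepwise, desymmetrised assembly of two identical halves is not repaid for a meso target. Above all, the ring closure must be run on a polyol in which a benzylic cation can be captured by a primary hydroxyl as readily as by the second benzylic one, the path to furofuran-type bis-ethers, so extra protection would be needed.
- Comparison: on precedent for its key step this alternative is at least as strong. The chosen strategy closes the oxolane before any primary hydroxyl exists, uses the mirror symmetry twice (double addition to 4, one cycloaddition for both hydroxymethyl carbons) and needs no protecting group beyond the phenol ethers.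

Key step: step 5

Remark: 8, 18 and 19 are meso; 6, 7 and 11–17 are racemates of which one enantiomer is drawn, which suffices because every chiral intermediate converges on the meso diol 18.

Step 1
Reactants: 1 syringaldehyde (4-hydroxy-3,5-dimethoxybenzaldehyde); 2 benzyl bromide
Product: 3 4-(benzyloxy)-3,5-dimethoxybenzaldehyde
Conditions: K2CO3, DMF, 60 °C
Reagents that add atoms: none
Why: Williamson ether synthesis: the phenoxide of 1, made more acidic by the para-formyl group, is benzylated on oxygen by SN2, and the aldehyde is untouched under carbonate.

Step 2
Reactants: 3 4-(benzyloxy)-3,5-dimethoxybenzaldehyde (2 equiv); 4 acetylene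
Product: 6 (1R*,4R*)-1,4-bis(4-benzyloxy-3,5-dimethoxyphenyl)but-2-yne-1,4-diol, via ethyne-1,2-diylbis(magnesium bromide) 5 (not isolated)
Conditions: 4 (1.0 equiv, metered) into EtMgBr (2.0 equiv), Et2O/toluene, rt → 40 °C; then 3 (2.0 equiv) in THF, 0 °C → rt; aq. NH4Cl; fractional crystallisation or chromatography
Reagents that add atoms: none
Why: Double deprotonation of 4 gives the bis(acetylide) 5, which adds twice to the non-enolisable aldehyde 3 (alkynyl Grignard 1,2-addition). No 1,4-induction across the rigid alkyne is expected, so the like (C2-symmetric) racemate 6 and the meso diastereomer F1 should form in comparable amounts; 6 is separated and recognised as the diastereomer that splits into two peaks on a chiral stationary phase.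

Step 3
Reactants: 6 (1R*,4R*)-1,4-bis(4-benzyloxy-3,5-dimethoxyphenyl)but-2-yne-1,4-diol
Product: 7 (2Z,1R*,4R*)-1,4-bis(4-benzyloxy-3,5-dimethoxyphenyl)but-2-ene-1,4-diol
Conditions: H2 (1 atm, 1 equiv uptake), 5% Pd/CaCO3 poisoned with Pb(OAc)2, quinoline, EtOAc, rt
Reagents that add atoms: none
Why: Lindlar semihydrogenation: syn delivery of H2 on the poisoned surface gives the Z-alkene needed for five-membered ring closure, while quinoline and the lead poison suppress over-reduction and hydrogenolysis of the benzyl ethers and benzylic alcohols; the carbinol centres are not touched.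

Step 4
Reactants: 7 (2Z,1R*,4R*)-1,4-bis(4-benzyloxy-3,5-dimethoxyphenyl)but-2-ene-1,4-diol
Product: 8 (2R,5S)-2,5-bis(4-benzyloxy-3,5-dimethoxyphenyl)-2,5-dihydrofuran (cis, meso)
Conditions: PPh3, DIAD, THF, 0 °C → rt
Reagents that add atoms: none
Why: Mitsunobu cyclodehydration of a 1,4-diol (through the dioxaphosphorane and alkoxyphosphonium alkoxide): one hydroxyl becomes the leaving group and is displaced intramolecularly by the other (5-exo-tet, SN2), so exactly one carbinol centre is inverted and the like diol 7 gives the cis dihydrofuran; the two hydroxyls of 7 are homotopic, so either mode of activation gives the same product. The 4-benzyloxy group, twisted out of conjugation between two methoxy groups, is only a weak π-donor, which should disfavour an ionising pathway.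

Step 5
Reactants: 8 (2R,5S)-2,5-bis(4-benzyloxy-3,5-dimethoxyphenyl)-2,5-dihydrofuran; 9 trichloroacetyl chloride
Product: 11 rac-(1R,2R,4S,5S)-2,4-bis(4-benzyloxy-3,5-dimethoxyphenyl)-7,7-dichloro-3-oxabicyclo[3.2.0]heptan-6-one, via dichloroketene 10 (not isolated)
Conditions: 9 (slow addition), Zn–Cu couple, Et2O/DME, ultrasound, 15–25 °C
Reagents that add atoms: none
Why: Zn–Cu reduces 9 to dichloroketene 10, an electrophilic ketene that adds to the unactivated cis-alkene C3=C4 of 8 in a concerted, asynchronous thermal [2+2] cycloaddition, usually described as [π2s+π2a], with the ketene approaching orthogonally and its carbonyl carbon leading. The closest known reaction type is the dichloroketene cycloaddition to cyclic cis-alkenes such as cyclopentene and the parent 2,5-dihydrofuran. The four-membered ring is closed by the cycloaddition itself: both σ-bonds (C3–C=O and C4–CCl2 in oxolane numbering) form in one suprafacial event on the alkene, so the ring fusion is necessarily cis. The two new stereocentres, C1 and C5 of the bicycle, are controlled by the C2/C5 aryl groups of 8, which both occupy one face of the nearly planar ring, so the ketene must arrive on the face bearing only H2 and H5, giving 2,3-trans, 3,4-cis, 4,5-trans. Facial selectivity is the only selectivity needed, because 8 has a mirror plane and the two orientations of the ketene are enantiomeric and converge later on the meso diol. A ketene-Claisen diversion through the acylated ring oxygen is disfavoured because the ring C–O bonds lie close to the nodal plane of the C3=C4 π bond and a chair transition state is out of reach, and DME is present to bind ZnCl2 so that the Lewis acid does not ionise the benzylic, allylic C–O bonds.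

Step 6
Reactants: 11 rac-(1R,2R,4S,5S)-2,4-bis(4-benzyloxy-3,5-dimethoxyphenyl)-7,7-dichloro-3-oxabicyclo[3.2.0]heptan-6-one
Product: 12 rac-2,4-bis(4-benzyloxy-3,5-dimethoxyphenyl)-3-oxabicyclo[3.2.0]heptan-6-one (cis ring fusion; aryl groups cis to each other and anti to the four-membered ring)
Conditions: Zn dust, NH4Cl, MeOH, rt
Reagents that add atoms: none
Why: Reductive dechlorination of an α,α-dichlorocyclobutanone by zinc (via the zinc enolate, protonated by NH4Cl/MeOH) is the standard sequel to dichloroketene cycloadditions; no stereocentre is touched and the near-neutral medium spares the benzylic ether bonds.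

Step 7
Reactants: 12 rac-2,4-bis(4-benzyloxy-3,5-dimethoxyphenyl)-3-oxabicyclo[3.2.0]heptan-6-one
Product: 13 rac-2,4-bis(4-benzyloxy-3,5-dimethoxyphenyl)-6-(trimethylsilyloxy)-3-oxabicyclo[3.2.0]hept-6-ene (ring stereochemistry as in 12)
Conditions: LiN(iPr)2, TMSCl (internal quench), THF, −78 °C; non-aqueous work-up
Reagents that add atoms: chlorotrimethylsilane, C[Si](C)(C)Cl
Why: Kinetic enolisation with a hindered amide base and in situ silylation (silyl enol ether formation): deprotonation occurs only at the unhindered C7 methylene, because an enolate toward the ring-fusion carbon C5 would place a double bond at the fusion of the four- and five-membered rings; the internal TMSCl quench keeps the electrophilic cyclobutanone from self-aldolisation.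

Step 8
Reactants: 13 rac-2,4-bis(4-benzyloxy-3,5-dimethoxyphenyl)-6-(trimethylsilyloxy)-3-oxabicyclo[3.2.0]hept-6-ene
Product: 15 rac-2,4-bis(4-benzyloxy-3,5-dimethoxyphenyl)-7-exo-hydroxy-3-oxabicyclo[3.2.0]heptan-6-one, via silyloxy epoxide 14 (not isolated)
Conditions: DMDO (acetone solution, 1.05 equiv), CH2Cl2, −40 → 0 °C; then AcOH, THF/H2O, 0 °C; used crude
Reagents that add atoms: dimethyldioxirane, CC1(C)OO1
Why: Rubottom oxidation: the electron-rich enol ether C6=C7 is epoxidised by neutral DMDO from the convex (exo) face, and mild acid opens the silyloxy epoxide 14 to the α-hydroxy ketone; DMDO is preferred to a peracid because cyclobutanones undergo Baeyer–Villiger oxidation very easily. The configuration of the new carbinol is irrelevant, since C7 becomes a formyl carbon in the next step.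

Step 9
Reactants: 15 rac-2,4-bis(4-benzyloxy-3,5-dimethoxyphenyl)-7-exo-hydroxy-3-oxabicyclo[3.2.0]heptan-6-one
Product: 17 rac-4,6-bis(4-benzyloxy-3,5-dimethoxyphenyl)-3-hydroxytetrahydro-1H,3H-furo[3,4-c]furan-1-one, via aldehyde acid 16 (not isolated)
Conditions: NaIO4, THF/H2O, 0 °C → rt
Reagents that add atoms: water, O
Why: Periodate cleavage of an α-hydroxy ketone through its hydrate, which the strained cyclobutanone forms readily and which supplies the extra oxygen, cuts C6–C7 and turns C6 into a carboxyl and C7 into a formyl group, with relief of ring strain as driving force. The cis pair should close to the cis-fused hydroxylactone 17 (lactol epimers), which shields the formyl-bearing stereocentre from epimerisation.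

Step 10
Reactants: 17 rac-4,6-bis(4-benzyloxy-3,5-dimethoxyphenyl)-3-hydroxytetrahydro-1H,3H-furo[3,4-c]furan-1-one
Product: 18 [(2R,3S,4R,5S)-2,5-bis(4-benzyloxy-3,5-dimethoxyphenyl)tetrahydrofuran-3,4-diyl]dimethanol (meso)
Conditions: LiAlH4, THF, 0 °C → reflux; Fieser work-up
Reagents that add atoms: none
Why: LiAlH4 reduces the lactol and lactone carbons (the masked aldehyde/acid pair) to two primary alcohols; reduction outruns any enolisation, so the 3,4-cis arrangement is kept, and the benzyl ethers and the ring ether are inert to hydride.

Step 11
Reactants: 18 [(2R,3S,4R,5S)-2,5-bis(4-benzyloxy-3,5-dimethoxyphenyl)tetrahydrofuran-3,4-diyl]dimethanol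
Product: 19 [(2R,3S,4R,5S)-2,5-bis(4-hydroxy-3,5-dimethoxyphenyl)tetrahydrofuran-3,4-diyl]dimethanol (target, meso)
Conditions: H2 (1 atm), 10% Pd/C, EtOAc/MeOH, rt
Reagents that add atoms: none
Why: Catalytic hydrogenolysis of aryl benzyl ethers: under neutral conditions at 1 atm the O–CH2Ph bonds should be cleaved far faster than the hindered secondary benzylic C–O bonds of the ring, and the reaction is stopped once 18 is consumed to avoid ring hydrogenolysis.

Compound list

1 | syringaldehyde (4-hydroxy-3,5-dimethoxybenzaldehyde) | COc1cc(C=O)cc(OC)c1O | starting material
2 | benzyl bromide | BrCc1ccccc1 | starting material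
3 | 4-(benzyloxy)-3,5-dimethoxybenzaldehyde | COc1cc(C=O)cc(OC)c1OCc1ccccc1 | intermediate
4 | acetylene (ethyne) | C#C | starting material
5 | ethyne-1,2-diylbis(magnesium bromide) | Br[Mg]C#C[Mg]Br | intermediate
6 | (1R*,4R*)-1,4-bis(4-benzyloxy-3,5-dimethoxyphenyl)but-2-yne-1,4-diol (like, C2-symmetric racemate; (1R,4R) drawn) | COc1cc([C@@H](O)C#C[C@H](O)c2cc(OC)c(OCc3ccccc3)c(OC)c2)cc(OC)c1OCc1ccccc1 | intermediate
7 | (2Z,1R*,4R*)-1,4-bis(4-benzyloxy-3,5-dimethoxyphenyl)but-2-ene-1,4-diol (like racemate; same spatial arrangement as drawn for 6) | COc1cc([C@@H](O)/C=C\[C@H](O)c2cc(OC)c(OCc3ccccc3)c(OC)c2)cc(OC)c1OCc1ccccc1 | intermediate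
8 | (2R,5S)-2,5-bis(4-benzyloxy-3,5-dimethoxyphenyl)-2,5-dihydrofuran (cis, meso) | COc1cc([C@H]2O[C@@H](c3cc(OC)c(OCc4ccccc4)c(OC)c3)C=C2)cc(OC)c1OCc1ccccc1 | intermediate
9 | trichloroacetyl chloride | ClC(=O)C(Cl)(Cl)Cl | starting material
10 | dichloroketene | O=C=C(Cl)Cl | intermediate
11 | rac-(1R,2R,4S,5S)-2,4-bis(4-benzyloxy-3,5-dimethoxyphenyl)-7,7-dichloro-3-oxabicyclo[3.2.0]heptan-6-one (cyclobutanone anti to both aryl groups) | COc1cc([C@H]2O[C@@H](c3cc(OC)c(OCc4ccccc4)c(OC)c3)[C@H](C5(Cl)Cl)[C@@H]2C5=O)cc(OC)c1OCc1ccccc1 | intermediate
12 | rac-2,4-bis(4-benzyloxy-3,5-dimethoxyphenyl)-3-oxabicyclo[3.2.0]heptan-6-one (cis-fused; aryl groups cis to each other, anti to the four-membered ring) | COc1cc([C@H]2O[C@@H](c3cc(OC)c(OCc4ccccc4)c(OC)c3)[C@H](C5)[C@@H]2C5=O)cc(OC)c1OCc1ccccc1 | intermediate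
13 | rac-2,4-bis(4-benzyloxy-3,5-dimethoxyphenyl)-6-(trimethylsilyloxy)-3-oxabicyclo[3.2.0]hept-6-ene (ring stereochemistry as in 12) | COc1cc([C@H]2O[C@@H](c3cc(OC)c(OCc4ccccc4)c(OC)c3)[C@H](C=C5O[Si](C)(C)C)[C@@H]25)cc(OC)c1OCc1ccccc1 | intermediate
14 | rac-2,4-bis(4-benzyloxy-3,5-dimethoxyphenyl)-6,7-epoxy-6-(trimethylsilyloxy)-3-oxabicyclo[3.2.0]heptane (epoxide on the convex, exo face) | COc1cc([C@H]2O[C@@H](c3cc(OC)c(OCc4ccccc4)c(OC)c3)[C@H]([C@H]6O[C@]65O[Si](C)(C)C)[C@@H]25)cc(OC)c1OCc1ccccc1 | intermediate
15 | rac-2,4-bis(4-benzyloxy-3,5-dimethoxyphenyl)-7-exo-hydroxy-3-oxabicyclo[3.2.0]heptan-6-one | COc1cc([C@H]2O[C@@H](c3cc(OC)c(OCc4ccccc4)c(OC)c3)[C@H]([C@@H](O)C5=O)[C@@H]25)cc(OC)c1OCc1ccccc1 | intermediate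
16 | rac-2,5-bis(4-benzyloxy-3,5-dimethoxyphenyl)-4-formyltetrahydrofuran-3-carboxylic acid (formyl and carboxyl cis to each other, trans to the aryl groups) | COc1cc([C@H]2O[C@@H](c3cc(OC)c(OCc4ccccc4)c(OC)c3)[C@H](C=O)[C@@H]2C(=O)O)cc(OC)c1OCc1ccccc1 | intermediate
17 | rac-4,6-bis(4-benzyloxy-3,5-dimethoxyphenyl)-3-hydroxytetrahydro-1H,3H-furo[3,4-c]furan-1-one (cis-fused; aryl groups on the face opposite the lactone ring; lactol carbon as epimers) | COc1cc([C@H]2O[C@@H](c3cc(OC)c(OCc4ccccc4)c(OC)c3)[C@H](C(O)OC5=O)[C@@H]25)cc(OC)c1OCc1ccccc1 | intermediate
18 | [(2R,3S,4R,5S)-2,5-bis(4-benzyloxy-3,5-dimethoxyphenyl)tetrahydrofuran-3,4-diyl]dimethanol (meso) | COc1cc([C@H]2O[C@@H](c3cc(OC)c(OCc4ccccc4)c(OC)c3)[C@H](CO)[C@@H]2CO)cc(OC)c1OCc1ccccc1 | intermediate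
19 | [(2R,3S,4R,5S)-2,5-bis(4-hydroxy-3,5-dimethoxyphenyl)tetrahydrofuran-3,4-diyl]dimethanol (meso) | COc1cc([C@H]2O[C@@H](c3cc(OC)c(O)c(OC)c3)[C@H](CO)[C@@H]2CO)cc(OC)c1O | target

Total number of steps: 11. Longest linear sequence: 11 steps, from 1 to 19; the route is fully linear, with 2, 4 and 9 entering as simple starting materials.

Least certain steps

Step 5 (key step). The likeliest failure is opening of the benzylic, allylic ring ether by ZnCl2 or by the acylating species (ionisation, O-acylation), or Friedel–Crafts-type acylation of the activated arenes. The alkene is also inductively deactivated by the ring oxygen, so the cycloaddition may be slow and ketene oligomerisation may win. Fallback: form the same two C–C bonds without the four-membered ring, by a divalent-palladium-catalysed syn bis(methoxycarbonylation) of the alkene of 8 (PdCl2 cat., CuCl2 as reoxidant, NaOAc, CO, MeOH, rt). This is a known cis-dicarbonylation of cyclic alkenes and should again take place on the face anti to the aryl groups, giving the dimethyl cis-3,4-diester F4. Reduction of F4 with LiAlH4 rejoins the route at 18 and bypasses 11–17. Its own weakness is β-hydride elimination of the alkylpalladium intermediate toward C5, which is why it is held in reserve.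

Step 4. The likeliest failure is partial ionisation of the alkoxyphosphonium intermediate, since the carbinol is benzylic and allylic. This would erode the single-inversion course and give the trans isomer, or lead to elimination to conjugated dienes. Fallback: give up stereospecific substitution and use an openly ionising, reversible closure. Treating 7 (or the unseparated diastereomer mixture from steps 2 and 3) with a catalytic sulfonic acid resin in CH2Cl2 over molecular sieves should give 8 together with the trans-dihydrofuran F3. The two are separated by chromatography; 8 is the isomer that gives a single peak on a chiral stationary phase. F3 is returned to the same acid to re-equilibrate through the ring-opened benzylic cation, so material is funnelled to 8.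

Step 8. The likeliest failures are hydrolysis of the labile cyclobutenyl silyl ether 13 back to 12 before oxidation, over-oxidation (Baeyer–Villiger-type ring expansion of the product, attack on the trialkoxyarenes), and acyloin-type ring contraction of 15 on handling. Fallback: hydroxylate the enolate directly. 12 is treated with KN(SiMe3)2 in THF at −78 °C and then with 2-(phenylsulfonyl)-3-phenyloxaziridine (Davis enolate oxidation). This gives 15 without passing through 13 and 14 and without any peroxide, and 15 is again carried crude into step 9.

Step 2. The likeliest failure is inefficient separation of 6 from its meso diastereomer; at best about half of the adduct is usable. Fallback: replace separation by catalyst control. The mixture of 6 and the meso ynediol F1 is oxidised with activated MnO2 (CH2Cl2, rt) to the ynedione F2. Its two carbonyl groups are then reduced independently by a Noyori-type asymmetric transfer hydrogenation (RuCl[(S,S)-TsDPEN](p-cymene), iPrOH, rt). Because the same catalyst enantiomer controls each carbinol, the like diastereomer 6 should dominate, essentially as one enantiomer, which is immaterial since 8 is meso. The route is rejoined at 6.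

Further compounds

F1 | step 2 | meso-(1R,4S)-1,4-bis(4-benzyloxy-3,5-dimethoxyphenyl)but-2-yne-1,4-diol | COc1cc([C@@H](O)C#C[C@@H](O)c2cc(OC)c(OCc3ccccc3)c(OC)c2)cc(OC)c1OCc1ccccc1
F2 | step 2 | 1,4-bis(4-benzyloxy-3,5-dimethoxyphenyl)but-2-yne-1,4-dione | COc1cc(C(=O)C#CC(=O)c2cc(OC)c(OCc3ccccc3)c(OC)c2)cc(OC)c1OCc1ccccc1
F3 | step 4 | rac-(2R,5R)-2,5-bis(4-benzyloxy-3,5-dimethoxyphenyl)-2,5-dihydrofuran (trans) | COc1cc([C@@H]2O[C@@H](c3cc(OC)c(OCc4ccccc4)c(OC)c3)C=C2)cc(OC)c1OCc1ccccc1
F4 | step 5 | dimethyl 2,5-bis(4-benzyloxy-3,5-dimethoxyphenyl)tetrahydrofuran-3,4-dicarboxylate (meso; ester groups cis to each other and trans to the aryl groups, as in 18) | COc1cc([C@H]2O[C@@H](c3cc(OC)c(OCc4ccccc4)c(OC)c3)[C@H](C(=O)OC)[C@@H]2C(=O)OC)cc(OC)c1OCc1ccccc1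
F0 | step 8 | none | none
A1 | alternative 1 | [(2R,3S,4R,5S)-2,5-bis(4-benzyloxy-3,5-dimethoxyphenyl)tetrahydrofuran-3,4-diyl]bis(methylene) diacetate | COc1cc([C@H]2O[C@@H](c3cc(OC)c(OCc4ccccc4)c(OC)c3)[C@H](COC(C)=O)[C@@H]2COC(C)=O)cc(OC)c1OCc1ccccc1
A2 | alternative 1 | meso-3,4-bis(acetoxymethyl)tetrahydrofuran-2,5-dicarboxylic acid (carboxyl groups cis to each other, trans to the acetoxymethyl groups) | OC(=O)[C@H]1O[C@@H](C(=O)O)[C@H](COC(C)=O)[C@@H]1COC(C)=O
A3 | alternative 1 | 2-(benzyloxy)-5-bromo-1,3-dimethoxybenzene | COc1cc(Br)cc(OC)c1OCc1ccccc1
A4 | alternative 1 | exo-3a,4,7,7a-tetrahydro-4,7-epoxyisobenzofuran-1,3-dione (exo oxanorbornene anhydride) | O=C1OC(=O)[C@@H]2[C@H]1[C@H]3C=C[C@@H]2O3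
A5 | alternative 2 | methyl trans-4-(acetoxymethyl)-2,5-bis(4-benzyloxy-3,5-dimethoxyphenyl)-4,5-dihydrofuran-3-carboxylate | COC(=O)C1=C(c2cc(OC)c(OCc3ccccc3)c(OC)c2)O[C@@H](c2cc(OC)c(OCc3ccccc3)c(OC)c2)[C@@H]1COC(C)=O
A6 | alternative 2 | methyl 3-(4-benzyloxy-3,5-dimethoxyphenyl)-3-oxopropanoate | COC(=O)CC(=O)c1cc(OC)c(OCc2ccccc2)c(OC)c1
A7 | alternative 2 | (E)-3-(4-benzyloxy-3,5-dimethoxyphenyl)allyl acetate (O-benzyl sinapyl acetate) | CC(=O)OC/C=C/c1cc(OC)c(OCc2ccccc2)c(OC)c1
A8 | alternative 2 | manganese triacetate | CC(=O)[O-].CC(=O)[O-].CC(=O)[O-].[Mn+3]
A9 | alternative 3 | trans,trans-3-[(4-benzyloxy-3,5-dimethoxyphenyl)(hydroxy)methyl]-5-(4-benzyloxy-3,5-dimethoxyphenyl)-4-[(isopropoxydimethylsilyl)methyl]dihydrofuran-2(3H)-one (one carbinol epimer drawn) | COc1cc([C@@H](O)[C@H]2C(=O)O[C@@H](c3cc(OC)c(OCc4ccccc4)c(OC)c3)[C@@H]2C[Si](C)(C)OC(C)C)cc(OC)c1OCc1ccccc1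
A10 | alternative 3 | 5-(4-benzyloxy-3,5-dimethoxyphenyl)furan-2(5H)-one | O=C1C=C[C@H](c2cc(OC)c(OCc3ccccc3)c(OC)c2)O1
A11 | alternative 3 | (isopropoxydimethylsilyl)methylmagnesium chloride | CC(C)O[Si](C)(C)C[Mg]Cl
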